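**Remark on the chemistry:** chromone numbering is used throughout (O1, C2, C3, C4, C4a, C5–C8, C8a). Ring A is the benzo ring, ring C the pyranone, ring B the 3,4,5-trimethoxyphenyl group. Acid chloride 6 is assumed to be made and used in the same operation without isolation.

## The problem

Target 11 is an isoflavone: a benzo ring (ring A) fused to a 4-pyranone (ring C) that carries a 3,4,5-trimethoxyphenyl group (ring B) at C3. It has no stereocentre, so the synthesis has to solve regiochemistry and oxidation level only. Ring C must be closed with the aryl group at C3 and not at C2, which means the C3–aryl bond has to be fixed before the ring is formed. Of the five phenolic oxygens, four are methyl ethers and one, at C6 next to the 7-methoxy group, is free. This oxygen must travel under a group that can be removed at the end without touching four aryl methyl ethers. The pyranone opens when hydroxide attacks C2, its C2=C3 bond can be over-reduced, strong Lewis acids can demethylate the contiguous trimethoxy array of ring B, and the free 6-hydroxy-7-methoxy arene is easily oxidised. A stereocentre appears only transiently (C3 of an isoflavanone) if ring C is closed one oxidation level down; it controls nothing and is erased again. The feature that makes the key step possible is that C2 is a lone CH bonded only to O1 and C3. At the chromanone level it is an O–CH2 unit and can be mapped onto the methyl carbon of a methoxy group ortho to the C4 carbonyl on ring A, so ring C can close at carbon by joining that methyl carbon to a carbenoid C3 that already bears ring B and the ketone.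

## Retrosynthesis

**11 from 10.** The O–CH2Ph bond at C6 is cut last. The free phenol would not survive DDQ, and it would trap a rhodium carbenoid by O–H insertion, so it stays masked until the end. Benzyl is preferred over alkyl or acyl groups because hydrogenolysis distinguishes it from the four methyl ethers and needs neither a strong Lewis acid (a risk for ring B) nor hydroxide (a risk for ring C). Compound 10 differs from 11 only in this group. The forward step must stop before the C2=C3 bond is reduced.

**10 from 9.** The C2=C3 double bond is taken back to a single bond, giving isoflavanone 9. This is the cost of the key disconnection: insertion into a methyl C–H bond delivers C2 as CH2, so the oxidation level is corrected afterwards. Compound 9 is not smaller than 10, but it opens ring C to a C–C bond-forming closure. The forward step is a dehydrogenation that has to spare the benzyl ether, and it removes the only stereocentre of the route.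

**9 from 8.** The C2–C3 bond is cut, opening ring C to diazoketone 8, in which C3 carries the diazo group between ring B and the C4 carbonyl and the future C2 is the methyl of the ortho-methoxy group. The neighbouring cuts (O1–C2, or C4–C4a with O1–C8a) need a free ortho-phenol set apart from the other ring A oxygens, plus a separate one-carbon reagent or an acidic acylation. The C2–C3 cut needs neither: both ring A methoxy groups enter as ordinary methyl ethers and one of them becomes C2. The precursor is an acyclic deoxybenzoin derivative. The forward reaction must make the carbenoid insert into a primary C–H bond next to oxygen in preference to attacking that oxygen.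

**8 from 7.** Removing the diazo group leads to deoxybenzoin 7. The C3 methylene is both benzylic and α to the ketone, so direct diazo transfer with an amidine base suffices and no activating acyl group has to be put on and taken off. The forward step needs only clean deprotonation at that methylene.

**7 from 4 and 6 (from 5).** The aryl–carbonyl bond C4–C4a is cut, giving arene 4 and acid chloride 6, which is made from commercial acid 5. The acyl group has to enter para to one methoxy group and ortho to the other, and this is the innate site of electrophilic substitution in 4. Cutting C3–C4 instead would require an acyl anion equivalent or an enolate arylation and more steps. Both fragments are simple benzene derivatives. The forward reaction needs a Lewis acid mild enough for a benzyl aryl ether.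

**4 from 3, and 3 from 1 via 2.** The benzyl ether is cut back to phenol 3, and the phenolic C–O bond is traced to the formyl group of aldehyde 1 by Dakin oxidation through formate 2. Aldehyde 1 already carries both methyl ethers in the right positions, so 3 has a single hydroxyl and benzylation is unambiguous. A starting aldehyde carrying only one of the two methyl ethers would cost an extra methylation step.

## Roads not taken

**Alternative 1:** The cut runs through C3–C4 and O1–C2 and divides the target into a salicylic acid half and an arylacetaldehyde half. In the forward direction 2-(3,4,5-trimethoxyphenyl)acetaldehyde A1 would be condensed with morpholine to the enamine 4-[(E)-2-(3,4,5-trimethoxyphenyl)ethenyl]morpholine A2. A2 would be acylated at its β-carbon by 2-acetoxy-5-(benzyloxy)-4-methoxybenzoyl chloride A3 in the presence of Et3N. Acidic work-up would then cleave the acetate, and the freed phenol would displace morpholine at C2 to give 6-(benzyloxy)-7-methoxy-3-(3,4,5-trimethoxyphenyl)-4H-chromen-4-one A4, the same substance as 10.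

- Merits: the route is convergent, the ring closure is of an established type, and A4 arrives at the isoflavone oxidation level, so no dehydrogenation, diazo compound or rhodium is needed.
- Weak points: A3 is a benzoic acid with three differently masked oxygens (acetate, methyl, benzyl) and would take more steps than the whole ring A sequence of the chosen route. A1 is an enolisable aldehyde prone to self-condensation. A2 is a conjugated styryl enamine, less nucleophilic than an aliphatic enamine and easily hydrolysed.
- Comparison: in precedent and directness of the key step this road is better. The chosen plan sets against it the short supply of both fragments (4 in two steps from 1, acid 5 bought), the absence of any need to tell apart the oxygens that become O1 and the 7-methoxy group, and a lower overall step count.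

**Alternative 2:** The cut is the C4–C4a bond, with O1–C8a and the C2=C3 bond already present in an aryloxyacrylic acid. (Z)-3-(4-Isopropoxy-3-methoxyphenoxy)-2-(3,4,5-trimethoxyphenyl)prop-2-enoic acid A5 would be treated with P2O5 in MeSO3H. The acylium ion would attack the aryloxy ring ortho to the ether oxygen and para to the methoxy group, giving 6-isopropoxy-7-methoxy-3-(3,4,5-trimethoxyphenyl)-4H-chromen-4-one A6.

- Merits: the site of attack is well activated and regiochemically safe, since the other ortho position lies between two oxygens. The isoflavone is formed directly, and Friedel–Crafts closure of aryloxyacrylic acids is a known route to chromones.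
- Weak points: a hot, strongly acidic, dehydrating medium meets an acid-labile aryl vinyl ether, a secondary alkyl aryl ether and two electron-rich rings open to sulfonylation or intermolecular acylation. Only the isomer of A5 with carboxyl and aryloxy cis can cyclise. Removal of the isopropyl group from A6 needs a boron or aluminium halide, which must discriminate against the Lewis-basic trimethoxy array of ring B.
- Comparison: the step count is similar and the precedent for the ring closure is better than for the chosen key step. The chosen plan offers a neutral, catalytic ring closure near room temperature and a hydrogenolytic deprotection that cannot touch a methyl ether.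

**Alternative 3:** Both C4–C4a and O1–C8a are cut, so ring A enters as an aryne. CsF would release the aryne from 3-(benzyloxy)-2-bromo-4-methoxy-6-(trimethylsilyl)phenyl trifluoromethanesulfonate A7. The enolate oxygen of methyl 3-oxo-2-(3,4,5-trimethoxyphenyl)propanoate A8 would add to the aryne carbon remote from bromine (C8a), and the aryl anion next to bromine (C4a) would attack the ester, giving 6-(benzyloxy)-5-bromo-7-methoxy-3-(3,4,5-trimethoxyphenyl)-4H-chromen-4-one A9.

- Merits: this is the most convergent road; two bonds form in one operation at the isoflavone level, and the bromine makes the aryne addition regioselective.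
- Weak points: A7 is a pentasubstituted benzene whose preparation alone would outrun the whole chosen route. The bromine serves only as a directing group and must be removed together with the benzyl group, which raises the risk of reducing C2=C3. Enolates of 1,3-dicarbonyl compounds tend to attack arynes at carbon, which leads to acyl–alkyl insertion and not to the chromone.
- Comparison: it is better in convergency and in bonds formed per step. The chosen plan sets against it fragments that are two steps or fewer from catalog compounds and no throwaway atoms beyond N2 and the benzyl group.

Key step: step 5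

## Route

**Step 1**
Reactants: 1 2,4-dimethoxybenzaldehyde
Product: 3 2,4-dimethoxyphenol, via 2,4-dimethoxyphenyl formate 2 (not isolated)
Conditions: 30% aq H2O2, H2SO4 (cat.), MeOH, rt
Reagents that add atoms: hydrogen peroxide, OO
Why: Acid-catalysed Dakin oxidation: the peroxyhemiacetal of 1 rearranges with migration of the electron-rich aryl group (Baeyer–Villiger type) to formate 2, which methanol cleaves in situ to the phenol.

**Step 2**
Reactants: 3 2,4-dimethoxyphenol
Product: 4 1-(benzyloxy)-2,4-dimethoxybenzene
Conditions: BnBr, K2CO3, DMF, rt
Reagents that add atoms: benzyl bromide, BrCc1ccccc1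
Why: Williamson ether synthesis (SN2 of the phenoxide on benzyl bromide); 3 has a single hydroxyl, so no selectivity question arises.

**Step 3**
Reactants: 4 1-(benzyloxy)-2,4-dimethoxybenzene; 5 2-(3,4,5-trimethoxyphenyl)acetic acid
Product: 7 1-[5-(benzyloxy)-2,4-dimethoxyphenyl]-2-(3,4,5-trimethoxyphenyl)ethanone, via 3,4,5-trimethoxyphenylacetyl chloride 6 (not isolated)
Conditions: 5, (COCl)2, DMF (cat.), CH2Cl2, 0 °C to rt, evaporate; then 4, SnCl4 (1.2 equiv, added last), CH2Cl2, −20 to 0 °C
Reagents that add atoms: none
Why: Acid chloride formation followed by Friedel–Crafts acylation; in 4 only C5 is para to one methoxy group, ortho to the other and unhindered, and SnCl4 is a Lewis acid that benzyl aryl ethers tolerate at low temperature. Adding SnCl4 to a mixture of 4 and 6 keeps 6 from acylating its own ring.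

**Step 4**
Reactants: 7 1-[5-(benzyloxy)-2,4-dimethoxyphenyl]-2-(3,4,5-trimethoxyphenyl)ethanone
Product: 8 1-[5-(benzyloxy)-2,4-dimethoxyphenyl]-2-diazo-2-(3,4,5-trimethoxyphenyl)ethanone
Conditions: 4-acetamidobenzenesulfonyl azide, DBU, MeCN, 0 °C to rt
Reagents that add atoms: 4-acetamidobenzenesulfonyl azide, CC(=O)Nc1ccc(cc1)S(=O)(=O)N=[N+]=[N-]
Why: Regitz diazo transfer: DBU deprotonates the benzylic, α-keto methylene of the deoxybenzoin, the enolate adds to the sulfonyl azide and the adduct collapses to the diazoketone and the sulfonamide.

**Step 5**
Reactants: 8 1-[5-(benzyloxy)-2,4-dimethoxyphenyl]-2-diazo-2-(3,4,5-trimethoxyphenyl)ethanone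
Product: 9 racemic 6-(benzyloxy)-7-methoxy-3-(3,4,5-trimethoxyphenyl)chroman-4-one
Conditions: Rh2(OAc)4 (2 mol %), CH2Cl2, 40 °C, slow addition of 8, 4 Å MS
Reagents that add atoms: none
Why: Proposed new method: Rh2(OAc)4, a divalent rhodium carboxylate, should expel N2 from 8 to give a donor–acceptor rhodium carbenoid at the future C3, flanked by ring B and the aryl ketone, which can insert into a C–H bond of the ortho-methoxy group (made hydridic by the adjacent oxygen lone pair) through a six-membered, three-centre transition state to form C2–C3; the closest known reaction type is the dirhodium-catalysed carbenoid C–H insertion next to an ether oxygen in ortho-alkoxyaryl diazoketones and related diazo esters, which gives 2-substituted chroman-4-ones and dihydrobenzofurans but has not been shown for the primary C–H bonds of an aryl methyl ether. Ring C closes at carbon by a 1,6 C–H insertion, the six-membered ring containing C3, C4, C4a, C8a, O1 and the former methyl carbon, now C2. The new stereocentre C3 is formed without control (achiral catalyst, no resident stereocentre), so 9 is racemic, which does not matter because step 6 flattens C3. The step needs insertion to outrun attack of the methoxy oxygen on the carbenoid (five-membered oxonium ylide, then methyl shift) and Wolff rearrangement. The stabilised, less electrophilic donor–acceptor carbenoid, the poor migratory aptitude of methyl (ylide formation should be reversible and unproductive) and the low temperature argue for insertion. Slow addition of 8 into dry solvent should suppress carbenoid dimerisation and O–H insertion into water. The benzylic CH2 of the benzyl ether, the para-methoxy group and the aryl C–H ortho to the ketone cannot compete, because they would require large-ring or four-membered transition states.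

**Step 6**
Reactants: 9 racemic 6-(benzyloxy)-7-methoxy-3-(3,4,5-trimethoxyphenyl)chroman-4-one
Product: 10 6-(benzyloxy)-7-methoxy-3-(3,4,5-trimethoxyphenyl)-4H-chromen-4-one
Conditions: DDQ, 1,4-dioxane, reflux
Reagents that add atoms: none
Why: DDQ dehydrogenation of an isoflavanone to the isoflavone (hydride abstraction from C2 of the enol, assisted by the O1 lone pair, then loss of a proton); it erases the C3 stereocentre, and a plain benzyl aryl ether is oxidised by DDQ far more slowly than the enolisable chromanone.

**Step 7**
Reactants: 10 6-(benzyloxy)-7-methoxy-3-(3,4,5-trimethoxyphenyl)-4H-chromen-4-one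
Product: 11 6-hydroxy-7-methoxy-3-(3,4,5-trimethoxyphenyl)-4H-chromen-4-one
Conditions: H2 (1 atm), 10% Pd/C, EtOAc/MeOH, rt, stopped after one equivalent of H2
Reagents that add atoms: none
Why: Hydrogenolysis of the benzyl aryl ether over Pd/C; the conjugated, trisubstituted C2=C3 bond of the vinylogous ester is reduced much more slowly and the methyl ethers are inert.

## Compound list

1 | 2,4-dimethoxybenzaldehyde | COc1ccc(C=O)c(OC)c1 | starting material
2 | 2,4-dimethoxyphenyl formate | COc1ccc(OC=O)c(OC)c1 | intermediate
3 | 2,4-dimethoxyphenol | COc1ccc(O)c(OC)c1 | intermediate
4 | 1-(benzyloxy)-2,4-dimethoxybenzene | COc1ccc(OCc2ccccc2)c(OC)c1 | intermediate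
5 | 2-(3,4,5-trimethoxyphenyl)acetic acid | COc1cc(CC(=O)O)cc(OC)c1OC | starting material
6 | 2-(3,4,5-trimethoxyphenyl)acetyl chloride | COc1cc(CC(Cl)=O)cc(OC)c1OC | intermediate
7 | 1-[5-(benzyloxy)-2,4-dimethoxyphenyl]-2-(3,4,5-trimethoxyphenyl)ethanone | COc1cc(OC)c(OCc2ccccc2)cc1C(=O)Cc1cc(OC)c(OC)c(OC)c1 | intermediate
8 | 1-[5-(benzyloxy)-2,4-dimethoxyphenyl]-2-diazo-2-(3,4,5-trimethoxyphenyl)ethanone | COc1cc(OC)c(OCc2ccccc2)cc1C(=O)C(=[N+]=[N-])c1cc(OC)c(OC)c(OC)c1 | intermediate
9 | racemic 6-(benzyloxy)-7-methoxy-3-(3,4,5-trimethoxyphenyl)chroman-4-one | COc1cc2OCC(c3cc(OC)c(OC)c(OC)c3)C(=O)c2cc1OCc1ccccc1 | intermediate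
10 | 6-(benzyloxy)-7-methoxy-3-(3,4,5-trimethoxyphenyl)-4H-chromen-4-one | COc1cc2occ(-c3cc(OC)c(OC)c(OC)c3)c(=O)c2cc1OCc1ccccc1 | intermediate
11 | 6-hydroxy-7-methoxy-3-(3,4,5-trimethoxyphenyl)-4H-chromen-4-one | COc1cc2occ(-c3cc(OC)c(OC)c(OC)c3)c(=O)c2cc1O | target

## Step count and risks

Total step count: 7. Longest linear sequence: 7 steps (1 to 11; acid 5 enters at step 3).

**Step 5 (key step, proposed new method).** The most likely failure is capture of the carbenoid by the methoxy oxygen, giving a five-membered oxonium ylide that then shifts its methyl group to carbon or to the enolate oxygen. This could outrun insertion because a primary C–H bond, even next to oxygen, inserts more slowly than the secondary C–H bonds of the known cases. Intermolecular carbenoid dimerisation is the second risk.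

The fallback is the classical deoxybenzoin route, which is known chemistry throughout. It sets out from acid 5, which is condensed with commercial 2-methoxybenzene-1,4-diol F1 in BF3·OEt2 at about 80 °C. This is a Friedel–Crafts acylation para to the methoxy group and ortho to a hydroxyl, and it should give 1-(2,5-dihydroxy-4-methoxyphenyl)-2-(3,4,5-trimethoxyphenyl)ethanone F2. F2 is then treated with BF3·OEt2, DMF and MsCl. A one-carbon unit is inserted at the methylene through a Vilsmeier-type iminium, the ring closes through the ortho-hydroxyl and dimethylamine is lost. The fallback comes back to the route at target 11.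

**Step 3.** The Lewis acid may cleave the benzyl ether or, by chelation to the new ketone, the methoxy group ortho to it. Acid chloride 6 may also acylate its own electron-rich ring.

The fallback sets out from 3 and moves the acylation ahead of the benzylation. Acetylation (Ac2O, pyridine) gives 2,4-dimethoxyphenyl acetate F3. Friedel–Crafts acylation of F3 with 6 (SnCl4, CH2Cl2, 0 °C) at the same ring position gives 2,4-dimethoxy-5-[(3,4,5-trimethoxyphenyl)acetyl]phenyl acetate F4. Methanolysis (K2CO3, MeOH) gives 1-(5-hydroxy-2,4-dimethoxyphenyl)-2-(3,4,5-trimethoxyphenyl)ethanone F5. Benzylation of F5 (BnBr, K2CO3, DMF) rejoins the route at 7.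

**Step 6.** On prolonged heating DDQ may abstract a benzylic hydride from the benzyl ether or oxidise the electron-rich ring B, and conversion may stall.

The fallback sets out from 9 and replaces direct dehydrogenation by selenation and elimination. Deprotonation with LiN(SiMe3)2 in THF at −78 °C and trapping with PhSeCl gives racemic 6-(benzyloxy)-7-methoxy-3-(phenylselanyl)-3-(3,4,5-trimethoxyphenyl)chroman-4-one F6. Oxidation with H2O2 gives 6-(benzyloxy)-7-methoxy-3-(phenylseleninyl)-3-(3,4,5-trimethoxyphenyl)chroman-4-one F7, which is not isolated. Its syn-elimination can engage only the C2 hydrogens, and the route is rejoined at 10.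

**Step 7.** Once the benzyl group is gone, the C2=C3 bond may be reduced to the isoflavanone.

The fallback sets out from 10 and reaches 11 without any new compound. It replaces reductive cleavage by a Lewis-acid dealkylation: BCl3 with pentamethylbenzene as benzyl cation scavenger in CH2Cl2 at −78 °C. This cannot reduce the double bond, and the low temperature protects the methyl ethers.

## Further compounds

F1 | step 5 | 2-methoxybenzene-1,4-diol | COc1cc(O)ccc1O
F2 | step 5 | 1-(2,5-dihydroxy-4-methoxyphenyl)-2-(3,4,5-trimethoxyphenyl)ethanone | COc1cc(O)c(cc1O)C(=O)Cc1cc(OC)c(OC)c(OC)c1
F3 | step 3 | 2,4-dimethoxyphenyl acetate | COc1ccc(OC(C)=O)c(OC)c1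
F4 | step 3 | 2,4-dimethoxy-5-[(3,4,5-trimethoxyphenyl)acetyl]phenyl acetate | COc1cc(OC)c(OC(C)=O)cc1C(=O)Cc1cc(OC)c(OC)c(OC)c1
F5 | step 3 | 1-(5-hydroxy-2,4-dimethoxyphenyl)-2-(3,4,5-trimethoxyphenyl)ethanone | COc1cc(OC)c(O)cc1C(=O)Cc1cc(OC)c(OC)c(OC)c1
F6 | step 6 | racemic 6-(benzyloxy)-7-methoxy-3-(phenylselanyl)-3-(3,4,5-trimethoxyphenyl)chroman-4-one | COc1cc2OCC([Se]c3ccccc3)(c3cc(OC)c(OC)c(OC)c3)C(=O)c2cc1OCc1ccccc1
F7 | step 6 | 6-(benzyloxy)-7-methoxy-3-(phenylseleninyl)-3-(3,4,5-trimethoxyphenyl)chroman-4-one | COc1cc2OCC([Se](=O)c3ccccc3)(c3cc(OC)c(OC)c(OC)c3)C(=O)c2cc1OCc1ccccc1
F0 | step 7 | none | none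
A1 | alternative 1 | 2-(3,4,5-trimethoxyphenyl)acetaldehyde | COc1cc(CC=O)cc(OC)c1OC
A2 | alternative 1 | 4-[(E)-2-(3,4,5-trimethoxyphenyl)ethenyl]morpholine | COc1cc(/C=C/N2CCOCC2)cc(OC)c1OC
A3 | alternative 1 | 2-acetoxy-5-(benzyloxy)-4-methoxybenzoyl chloride | COc1cc(OC(C)=O)c(C(Cl)=O)cc1OCc1ccccc1
A4 | alternative 1 | 6-(benzyloxy)-7-methoxy-3-(3,4,5-trimethoxyphenyl)-4H-chromen-4-one (identical with 10) | COc1cc2occ(-c3cc(OC)c(OC)c(OC)c3)c(=O)c2cc1OCc1ccccc1
A5 | alternative 2 | (Z)-3-(4-isopropoxy-3-methoxyphenoxy)-2-(3,4,5-trimethoxyphenyl)prop-2-enoic acid | COc1cc(O/C=C(\C(O)=O)c2cc(OC)c(OC)c(OC)c2)ccc1OC(C)C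
A6 | alternative 2 | 6-isopropoxy-7-methoxy-3-(3,4,5-trimethoxyphenyl)-4H-chromen-4-one | COc1cc2occ(-c3cc(OC)c(OC)c(OC)c3)c(=O)c2cc1OC(C)C
A7 | alternative 3 | 3-(benzyloxy)-2-bromo-4-methoxy-6-(trimethylsilyl)phenyl trifluoromethanesulfonate | COc1cc([Si](C)(C)C)c(OS(=O)(=O)C(F)(F)F)c(Br)c1OCc1ccccc1
A8 | alternative 3 | methyl 3-oxo-2-(3,4,5-trimethoxyphenyl)propanoate | COC(=O)C(C=O)c1cc(OC)c(OC)c(OC)c1
A9 | alternative 3 | 6-(benzyloxy)-5-bromo-7-methoxy-3-(3,4,5-trimethoxyphenyl)-4H-chromen-4-one | COc1cc2occ(-c3cc(OC)c(OC)c(OC)c3)c(=O)c2c(Br)c1OCc1ccccc1
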